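## Retrosynthetic overview

1. Target ⇒ cut the ester C–O bond: (−)-lariciresinol + (E)-p-coumaric acid, joined last by a phenol-tolerant Mitsunobu esterification.
2. (−)-Lariciresinol ⇒ cut the benzylic C2–O1 bond of the oxolane (key step, the only ring made): C2-symmetric (S,S)-secoisolariciresinol, closed by dehydrogenative cycloetherification through a p-quinone methide, which sets C2.
3. (S,S)-Secoisolariciresinol ⇒ an (S,S)-2,3-dibenzylsuccinyl bis-imide; one LiAlH4 step frees both CH2OH groups, both phenols and the auxiliary.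
4. Bis-imide ⇒ auxiliary-controlled oxidative enolate homocoupling of one imide (sets C3 and C4); the imide comes from dihydroferulic acid and (R)-4-benzyl-oxazolidin-2-one, with the phenol masked as a pivalate in the same pot.
5. Ring order: the arenes are bought; the oxolane is closed in the fourth of five steps and the ester is made last.

Assumption: the target is taken exactly as drawn, which reads as (2R,3S,4S) at the oxolane (O1, C2 aryl, C3 CH2O-acyl, C4 benzyl; aryl trans to the C3 arm, C3 and C4 arms cis), i.e. the p-coumarate of (−)-lariciresinol; dihydroferulic acid is bought.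

## Route

**Step 1**
Reactants: 1 3-(4-hydroxy-3-methoxyphenyl)propanoic acid (dihydroferulic acid); 2 (R)-4-benzyl-1,3-oxazolidin-2-one
Product: 4 (4R)-4-benzyl-3-[3-(3-methoxy-4-pivaloyloxyphenyl)propanoyl]-1,3-oxazolidin-2-one, via mixed pivalic anhydride 3 (not isolated)
Conditions: PivCl (2.2 equiv), NEt3 (3.5 equiv), DMAP (5 mol%), THF, −10 → 0 °C, 1 h; then 2 (1.0 equiv), LiCl (1.1 equiv), rt, 12 h
Reagents that add atoms: pivaloyl chloride, CC(C)(C)C(=O)Cl
Why: Mixed-anhydride N-acylation of an Evans auxiliary, in which pivaloyl chloride converts the acid into the mixed anhydride and the phenol into its aryl pivalate, and the LiCl-activated oxazolidinone attacks the less hindered anhydride carbonyl; no stereocentre is formed and the pivalate (no α-hydrogen) needs no separate step to put on or take off.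

**Step 2**
Reactants: 4 (4R)-4-benzyl-3-[3-(3-methoxy-4-pivaloyloxyphenyl)propanoyl]-1,3-oxazolidin-2-one (two molecules)
Product: 7 (2S,3S)-1,4-bis[(4R)-4-benzyl-2-oxo-1,3-oxazolidin-3-yl]-2,3-bis(3-methoxy-4-pivaloyloxybenzyl)butane-1,4-dione, via lithium Z-enolate 5 (not isolated), via trichlorotitanium enolate 6 (not isolated)
Conditions: LiN(iPr)2 (1.05 equiv), THF, −78 °C, 45 min; then TiCl4 (1.1 equiv), −78 → −20 °C, 3 h
Reagents that add atoms: none
Why: Oxidative enolate homocoupling in which tetravalent titanium is reduced to trivalent titanium; both chelated Z-enolates bond through the face opposite the C4 benzyl group of the (R)-auxiliary, which gives the C2-symmetric (S,S) dimer and so sets both future C3 and C4 of the oxolane.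

**Step 3**
Reactants: 7 (2S,3S)-1,4-bis[(4R)-4-benzyl-2-oxo-1,3-oxazolidin-3-yl]-2,3-bis(3-methoxy-4-pivaloyloxybenzyl)butane-1,4-dione
Product: 8 (2S,3S)-2,3-bis(4-hydroxy-3-methoxybenzyl)butane-1,4-diol ((S,S)-secoisolariciresinol)
Conditions: LiAlH4 (6 equiv), THF, 0 °C → rt, 3 h; aq. KNaC4H4O6 work-up
Reagents that add atoms: none
Why: Hydride reduction of the exocyclic imide carbonyls to CH2OH releases the auxiliary and, in the same operation, reduces the aryl pivalates to free phenols; hydride addition is faster than enolisation, so the two stereocentres are kept.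

**Step 4**
Reactants: 8 (2S,3S)-2,3-bis(4-hydroxy-3-methoxybenzyl)butane-1,4-diol
Product: 10 4-[(2R,3S,4S)-4-(4-hydroxy-3-methoxybenzyl)-3-(hydroxymethyl)oxolan-2-yl]-2-methoxyphenol ((−)-lariciresinol), via p-quinone methide 9 (not isolated)
Conditions: 3,6-di-tert-butyl-9-mesityl-10-phenylacridinium tetrafluoroborate (5 mol%), Co(dmgH)2(py)Cl (10 mol%; dmgH = dimethylglyoximate), 2,6-lutidine (0.5 equiv), degassed MeCN (5 mM), 450 nm LEDs, 20 °C, Ar, stopped at about 60% conversion, 8 recovered and recycled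
Reagents that add atoms: none
Why: Proposed new method: oxidant-free, hydrogen-evolving dehydrogenative cycloetherification of a free 4-alkylguaiacol, in which the excited acridinium oxidises the phenol (proton-coupled, lutidine) to its phenoxyl radical, divalent cobalt (formed from the trivalent precatalyst by the acridinyl radical) removes the weak benzylic hydrogen para to oxygen (directly or by radical capture and β-hydride elimination) to give p-quinone methide 9 and a cobalt hydride that releases H2 on protonation, and the γ-hydroxyl then adds 5-exo to the quinone methide with rearomatisation; allylic 1,3-strain keeps H-3 eclipsed with the quinone methide ring in the envelope transition state so the C2 aryl ends up trans to the C3 hydroxymethyl (2R), and the C2 symmetry of 8 makes either aryl/hydroxyl pair give the same product; the closest known reaction types are acridinium/cobaloxime hydrogen-evolving dehydrogenative C–O couplings and desaturations, and the oxidation of 4-alkylphenols to quinone methides by DDQ.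

**Step 5**
Reactants: 10 (−)-lariciresinol; 11 (E)-3-(4-hydroxyphenyl)prop-2-enoic acid (p-coumaric acid)
Product: 13 [(2R,3S,4S)-2-(4-hydroxy-3-methoxyphenyl)-4-(4-hydroxy-3-methoxybenzyl)oxolan-3-yl]methyl (E)-3-(4-hydroxyphenyl)prop-2-enoate (lariciresinol p-coumarate), via alkoxyphosphonium p-coumarate 12 (not isolated)
Conditions: 11 (1.3 equiv), PPh3 (1.3 equiv), DIAD (1.3 equiv, slow addition), THF, 0 °C → rt, 6 h
Reagents that add atoms: none
Why: Mitsunobu esterification in which the carboxylic acid (pKa about 4.5) is engaged far faster than the three phenols (pKa about 10), the alkoxyphosphonium of the only aliphatic alcohol is displaced by carboxylate at a primary carbon, and no stereocentre or the E-alkene is touched.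

## Compound list

1 | 3-(4-hydroxy-3-methoxyphenyl)propanoic acid (dihydroferulic acid) | COc1cc(CCC(=O)O)ccc1O | starting material
2 | (R)-4-benzyl-1,3-oxazolidin-2-one | O=C1N[C@H](Cc2ccccc2)CO1 | starting material
3 | 3-(3-methoxy-4-pivaloyloxyphenyl)propanoic pivalic anhydride | COc1cc(CCC(=O)OC(=O)C(C)(C)C)ccc1OC(=O)C(C)(C)C | intermediate
4 | (4R)-4-benzyl-3-[3-(3-methoxy-4-pivaloyloxyphenyl)propanoyl]-1,3-oxazolidin-2-one | COc1cc(CCC(=O)N2[C@H](Cc3ccccc3)COC2=O)ccc1OC(=O)C(C)(C)C | intermediate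
5 | lithium Z-enolate of 4 | [Li]O/C(=C\Cc1ccc(OC(=O)C(C)(C)C)c(OC)c1)N1[C@H](Cc2ccccc2)COC1=O | intermediate
6 | trichlorotitanium Z-enolate of 4 | Cl[Ti](Cl)(Cl)O/C(=C\Cc1ccc(OC(=O)C(C)(C)C)c(OC)c1)N1[C@H](Cc2ccccc2)COC1=O | intermediate
7 | (2S,3S)-1,4-bis[(4R)-4-benzyl-2-oxo-1,3-oxazolidin-3-yl]-2,3-bis(3-methoxy-4-pivaloyloxybenzyl)butane-1,4-dione | O=C([C@@H](Cc1ccc(OC(=O)C(C)(C)C)c(OC)c1)[C@H](Cc1ccc(OC(=O)C(C)(C)C)c(OC)c1)C(=O)N1[C@H](Cc2ccccc2)COC1=O)N1[C@H](Cc2ccccc2)COC1=O | intermediate
8 | (2S,3S)-2,3-bis(4-hydroxy-3-methoxybenzyl)butane-1,4-diol ((S,S)-secoisolariciresinol) | OC[C@@H](Cc1ccc(O)c(OC)c1)[C@@H](CO)Cc1ccc(O)c(OC)c1 | intermediate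
9 | 4-[(2S,3S)-4-hydroxy-2-(hydroxymethyl)-3-(4-hydroxy-3-methoxybenzyl)butylidene]-2-methoxycyclohexa-2,5-dien-1-one (p-quinone methide) | COC1=CC(=C[C@H](CO)[C@@H](CO)Cc2ccc(O)c(OC)c2)C=CC1=O | intermediate
10 | 4-[(2R,3S,4S)-4-(4-hydroxy-3-methoxybenzyl)-3-(hydroxymethyl)oxolan-2-yl]-2-methoxyphenol ((−)-lariciresinol) | COc1cc(C[C@@H]2CO[C@@H](c3ccc(O)c(OC)c3)[C@@H]2CO)ccc1O | intermediate
11 | (E)-3-(4-hydroxyphenyl)prop-2-enoic acid (p-coumaric acid) | O=C(O)/C=C/c1ccc(O)cc1 | starting material
12 | alkoxy(triphenyl)phosphonium of 10 as its p-coumarate salt | COc1cc(C[C@@H]2CO[C@@H](c3ccc(O)c(OC)c3)[C@@H]2CO[P+](c4ccccc4)(c5ccccc5)c6ccccc6)ccc1O.[O-]C(=O)/C=C/c1ccc(O)cc1 | intermediate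
13 | lariciresinol p-coumarate | COc1cc(C[C@@H]2CO[C@@H](c3ccc(O)c(OC)c3)[C@@H]2COC(=O)/C=C/c2ccc(O)cc2)ccc1O | target

## Step count and risks

Total steps: 5. Longest linear sequence: 5 (from 1).

**Step 4 (the proposed new step).** The guaiacyl phenoxyl radical may dimerise (C5–C5 or O4–C5) before cobalt takes the benzylic hydrogen. Product 10 still carries an oxidisable 4-hydroxybenzyl group and a benzylic ether C–H, so a second closure to the furofuran or ring-opening oxidation can follow. This is why the reaction is run dilute and to partial conversion; a realistic ceiling is about 45–50% per pass. The other arene can also close onto the quinone methide to give the aryltetralin.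

Fallback by known chemistry, setting out from 8 and coming back at 10: the two phenols are benzylated selectively (BnBr, K2CO3, acetone, reflux) to (2S,3S)-2,3-bis[4-(benzyloxy)-3-methoxybenzyl]butane-1,4-diol F1. Stoichiometric DDQ (1.1 equiv, NaHCO3, 4 Å sieves, CH2Cl2, 0 °C) then abstracts hydride from one 4-alkoxybenzylic position, and the γ-hydroxyl captures the cation to give the 2,3-trans oxolane {(2R,3S,4S)-2-[4-(benzyloxy)-3-methoxyphenyl]-4-[4-(benzyloxy)-3-methoxybenzyl]oxolan-3-yl}methanol F2. Hydrogenolysis (H2 1 atm, 10% Pd/C, EtOAc, rt, monitored to spare the benzylic ring C–O bond) gives 10.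

**Step 2.** The homocoupling may give a modest yield or a diastereomer mixture that is hard to separate, and the enolate could attack the aryl pivalate.

Fallback, setting out from 4 and coming back at 8, builds the two centres one at a time:
- Evans alkylation of 4 (NaN(SiMe3)2, tert-butyl bromoacetate, THF, −78 °C) gives tert-butyl (3S)-4-[(4R)-4-benzyl-2-oxo-1,3-oxazolidin-3-yl]-3-(3-methoxy-4-pivaloyloxybenzyl)-4-oxobutanoate F3.
- LiBH4/H2O (1.1 equiv each, Et2O, 0 °C) reduces only the imide to tert-butyl (3S)-3-(hydroxymethyl)-4-(3-methoxy-4-pivaloyloxyphenyl)butanoate F4.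
- TFA in CH2Cl2 closes this to (4S)-4-(3-methoxy-4-pivaloyloxybenzyl)oxolan-2-one F5.
- The lactone enolate (LiN(SiMe3)2, THF, −78 °C) is alkylated anti to the C4 substituent with commercial 4-(benzyloxy)-3-methoxybenzyl bromide to give the trans lactone (3S,4S)-3-[4-(benzyloxy)-3-methoxybenzyl]-4-(3-methoxy-4-pivaloyloxybenzyl)oxolan-2-one F6.
- LiAlH4 (THF, 0 °C) opens the lactone and removes the pivalate to give (2S,3S)-2-[4-(benzyloxy)-3-methoxybenzyl]-3-(4-hydroxy-3-methoxybenzyl)butane-1,4-diol F7.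
- H2, 10% Pd/C, EtOH gives 8.

**Step 5.** With three free phenols present, some phenol O-alkylation or oligomer formation can compete, and the β-branched primary carbon slows the displacement.

Fallback, setting out from 10 and coming back at 13, builds the cinnamate double bond instead of esterifying the preformed acid. Meldrum's acid (1.1 equiv, toluene, 85 °C) acylates the aliphatic hydroxyl to give the malonate half-ester 3-{[(2R,3S,4S)-2-(4-hydroxy-3-methoxyphenyl)-4-(4-hydroxy-3-methoxybenzyl)oxolan-3-yl]methoxy}-3-oxopropanoic acid F8. Knoevenagel–Doebner condensation with 4-hydroxybenzaldehyde (pyridine, cat. piperidine, 60 °C) with decarboxylation gives the E-configured ester 13.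

## Further compounds

F1 | step 4 | (2S,3S)-2,3-bis[4-(benzyloxy)-3-methoxybenzyl]butane-1,4-diol | OC[C@@H](Cc1ccc(OCc2ccccc2)c(OC)c1)[C@@H](CO)Cc1ccc(OCc2ccccc2)c(OC)c1
F2 | step 4 | {(2R,3S,4S)-2-[4-(benzyloxy)-3-methoxyphenyl]-4-[4-(benzyloxy)-3-methoxybenzyl]oxolan-3-yl}methanol | COc1cc(C[C@@H]2CO[C@@H](c3ccc(OCc4ccccc4)c(OC)c3)[C@@H]2CO)ccc1OCc1ccccc1
F3 | step 2 | tert-butyl (3S)-4-[(4R)-4-benzyl-2-oxo-1,3-oxazolidin-3-yl]-3-(3-methoxy-4-pivaloyloxybenzyl)-4-oxobutanoate | CC(C)(C)OC(=O)C[C@H](Cc1ccc(OC(=O)C(C)(C)C)c(OC)c1)C(=O)N1[C@H](Cc2ccccc2)COC1=O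
F4 | step 2 | tert-butyl (3S)-3-(hydroxymethyl)-4-(3-methoxy-4-pivaloyloxyphenyl)butanoate | CC(C)(C)OC(=O)C[C@H](Cc1ccc(OC(=O)C(C)(C)C)c(OC)c1)CO
F5 | step 2 | (4S)-4-(3-methoxy-4-pivaloyloxybenzyl)oxolan-2-one | O=C1C[C@H](Cc2ccc(OC(=O)C(C)(C)C)c(OC)c2)CO1
F6 | step 2 | (3S,4S)-3-[4-(benzyloxy)-3-methoxybenzyl]-4-(3-methoxy-4-pivaloyloxybenzyl)oxolan-2-one | O=C1OC[C@@H](Cc2ccc(OC(=O)C(C)(C)C)c(OC)c2)[C@@H]1Cc1ccc(OCc2ccccc2)c(OC)c1
F7 | step 2 | (2S,3S)-2-[4-(benzyloxy)-3-methoxybenzyl]-3-(4-hydroxy-3-methoxybenzyl)butane-1,4-diol | OC[C@@H](Cc1ccc(OCc2ccccc2)c(OC)c1)[C@@H](CO)Cc1ccc(O)c(OC)c1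
F8 | step 5 | 3-{[(2R,3S,4S)-2-(4-hydroxy-3-methoxyphenyl)-4-(4-hydroxy-3-methoxybenzyl)oxolan-3-yl]methoxy}-3-oxopropanoic acid | COc1cc(C[C@@H]2CO[C@@H](c3ccc(O)c(OC)c3)[C@@H]2COC(=O)CC(=O)O)ccc1O
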